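**Retrosynthetic overview**

1. Ring B carries OH at C1, the aryl ether oxygen at C2 and the two-carbon chain to ring A at C4. This 1,2,4-pattern is the aromatised form of a 2-aryloxy-4-alkylcyclohex-2-en-1-one, so ring B is built last and de novo: target ⇐ cyclohexenone 15 by dehydrogenation and debenzylation.
2. Enone 15 ⇐ aldehyde 3 (ring A plus C3 and C4) and aryloxymethyl vinyl ketone 12 (C5, C6, C1, C2 and rings C and D). The Michael addition forms C4–C5, the aldol condensation forms C2–C3.
3. Vinyl ketone 12 ⇐ phenol 9, bromo Weinreb amide 10 and vinylmagnesium bromide. The C2–O bond of the later diaryl ether is thus made as an alkyl aryl ether at sp3 carbon.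
4. Phenol 9 ⇐ B-alkyl Suzuki coupling of hydroborated 4-acetoxystyrene 6 with 1,4-bis(benzyloxy)-2-bromobenzene 5. Aldehyde 3 ⇐ acid 1.
5. Rings A, C and D are bought; ring B is the only ring formed.

Key step: step 7

Remark: ring A is the 3-methoxyphenyl ring, ring B the central phenol (numbered as above, also in its cyclohexenone form), ring C the para-phenylene ether ring and ring D the hydroquinone. The target is achiral, and the one stereocentre met on the way (C4 of 13 to 15) is carried as the racemate.

**Route**

Step 1
Reactants: 1 4-(3-methoxyphenyl)butanoic acid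
Product: 2 4-(3-methoxyphenyl)butan-1-ol
Conditions: BH3·THF, THF, 0 °C to rt; H2O quench
Reagents that add atoms: none
Why: Borane reduction of a carboxylic acid proceeds rapidly through the acyloxyborane and should leave the aryl methyl ether untouched.

Step 2
Reactants: 2 4-(3-methoxyphenyl)butan-1-ol
Product: 3 4-(3-methoxyphenyl)butanal
Conditions: TEMPO (10 mol%), PhI(OAc)2, CH2Cl2, rt
Reagents that add atoms: none
Why: The oxoammonium-mediated (TEMPO) oxidation of a primary alcohol should stop at the aldehyde in the absence of water and does not attack the anisole ring.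

Step 3
Reactants: 4 2-bromobenzene-1,4-diol
Product: 5 1,4-bis(benzyloxy)-2-bromobenzene
Conditions: BnBr, K2CO3, DMF, rt, under N2
Reagents that add atoms: benzyl bromide, BrCc1ccccc1
Why: In this Williamson ether synthesis both phenoxides are alkylated by the benzylic bromide, and the aryl bromide is inert to these conditions.

Step 4
Reactants: 6 4-ethenylphenyl acetate (4-acetoxystyrene); 5 1,4-bis(benzyloxy)-2-bromobenzene
Product: 9 4-[2-[2,5-bis(benzyloxy)phenyl]ethyl]phenol, via B-alkyl-9-BBN adduct 7 (not isolated), via aryl acetate 8 (not isolated)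
Conditions: 6, 9-BBN, THF, 0 °C to rt; then 5, PdCl2(dppf) (3 mol%), 3 M aq NaOH, THF, 65 °C; dilute HCl work-up
Reagents that add atoms: none
Why: Anti-Markovnikov hydroboration of the styrene by 9-BBN followed by B-alkyl Suzuki–Miyaura coupling with the aryl bromide should form the CH2–CH2 bridge between rings C and D; the aqueous NaOH that activates the borane also saponifies the aryl acetate, and the benzyl ethers are safe from palladium in the absence of hydrogen.

Step 5
Reactants: 9 4-[2-[2,5-bis(benzyloxy)phenyl]ethyl]phenol; 10 2-bromo-N-methoxy-N-methylacetamide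
Product: 11 2-[4-[2-[2,5-bis(benzyloxy)phenyl]ethyl]phenoxy]-N-methoxy-N-methylacetamide
Conditions: K2CO3, acetone, reflux
Reagents that add atoms: none
Why: Williamson alkylation of the phenoxide by the carbonyl-activated primary bromide should be clean and places the ring C oxygen on the carbon that becomes C2 of ring B.

Step 6
Reactants: 11 2-[4-[2-[2,5-bis(benzyloxy)phenyl]ethyl]phenoxy]-N-methoxy-N-methylacetamide
Product: 12 1-[4-[2-[2,5-bis(benzyloxy)phenyl]ethyl]phenoxy]but-3-en-2-one
Conditions: CH2=CHMgBr, THF, −20 to 0 °C; inverse quench into cold 1 M HCl/Et2O; kept cold with a trace of BHT and used at once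
Reagents that add atoms: vinylmagnesium bromide, C=C[Mg]Br
Why: In this Weinreb ketone synthesis the magnesium chelate of the tetrahedral adduct prevents a second addition and collapses to the vinyl ketone only on quench, and the acidic inverse quench protonates the released amine so that it should not add to the new enone.

Step 7
Reactants: 3 4-(3-methoxyphenyl)butanal; 12 1-[4-[2-[2,5-bis(benzyloxy)phenyl]ethyl]phenoxy]but-3-en-2-one
Product: 15 2-[4-[2-[2,5-bis(benzyloxy)phenyl]ethyl]phenoxy]-4-[2-(3-methoxyphenyl)ethyl]cyclohex-2-en-1-one (racemic at C4), via keto aldehyde 13 (not isolated), via aldol 14 (not isolated)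
Conditions: 3 (1.5 equiv), Et2NH (30 mol%), THF, rt; then aq KOH (0.3 equiv), nBu4NOH (cat.), THF, 50 °C
Reagents that add atoms: none
Why: Diethylamine converts aldehyde 3 into an enamine whose nucleophilic carbon (the later C4) adds to the terminal carbon of vinyl ketone 12 (the later C5), and hydrolysis of the iminium returns the amine and gives keto aldehyde 13; hydroxide then enolises the ketone toward the aryloxy-bearing carbon, which attacks the aldehyde carbon (C2–C3 bond) to give aldol 14, and E1cB loss of water gives enone 15. The closest known reaction type is the amine-catalysed Michael addition of unmodified aldehydes to vinyl ketones followed by base-mediated aldol condensation to 4-substituted cyclohex-2-enones, that is a Robinson annulation, in which alkoxymethyl vinyl ketones are established partners. Ring B closes in the aldol step by a 6-(enolendo)-exo-trig attack. The only stereocentre left in 15 is C4; it forms without control as the racemate, which does not matter because it becomes an aromatic carbon in step 8. The aldol must go through C2 and not C6, and ring size secures this, since attack from C6 on the aldehyde or from C4 on the ketone could only give a cyclobutanol reversibly, while the aryloxy group also makes the C2 hydrogens the more acidic ones. The cross Michael addition must outrun self-aldol of 3 and oligomerisation of 12, which the weakly basic secondary amine, the excess of 3 and slow addition of 12 should secure.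

Step 8
Reactants: 15 2-[4-[2-[2,5-bis(benzyloxy)phenyl]ethyl]phenoxy]-4-[2-(3-methoxyphenyl)ethyl]cyclohex-2-en-1-one
Product: 16 2-[4-[2-[2,5-bis(benzyloxy)phenyl]ethyl]phenoxy]-4-[2-(3-methoxyphenyl)ethyl]phenol
Conditions: Pd(OCOCF3)2 (5 mol%), 2-(dimethylamino)pyridine (10 mol%), TsOH·H2O (20 mol%), O2 (1 atm), DMSO, 80 °C
Reagents that add atoms: none
Why: In this aerobic dehydrogenation by divalent palladium, a palladium enolate at C6 should undergo beta-hydride elimination of H-5 to a cyclohexa-2,5-dienone that still carries H at C4 and tautomerises to the phenol, while oxygen reoxidises the palladium hydride and the ethers are untouched.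

Step 9
Reactants: 16 2-[4-[2-[2,5-bis(benzyloxy)phenyl]ethyl]phenoxy]-4-[2-(3-methoxyphenyl)ethyl]phenol
Product: 17 2-[2-[4-[2-hydroxy-5-[2-(3-methoxyphenyl)ethyl]phenoxy]phenyl]ethyl]benzene-1,4-diol (CNP0211397.0)
Conditions: H2 (1 atm), 10% Pd/C, EtOAc–MeOH, rt; filtration and concentration under argon
Reagents that add atoms: none
Why: Heterogeneous hydrogenolysis should cleave both benzyl aryl ethers, whereas the methyl ether and the diaryl ether are stable; the hydroquinone is handled without air to avoid quinone formation.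

**Compound list**

1 | 4-(3-methoxyphenyl)butanoic acid | COc1cccc(CCCC(=O)O)c1 | starting material
2 | 4-(3-methoxyphenyl)butan-1-ol | COc1cccc(CCCCO)c1 | intermediate
3 | 4-(3-methoxyphenyl)butanal | COc1cccc(CCCC=O)c1 | intermediate
4 | 2-bromobenzene-1,4-diol | Oc1ccc(O)c(Br)c1 | starting material
5 | 1,4-bis(benzyloxy)-2-bromobenzene | Brc1cc(OCc2ccccc2)ccc1OCc1ccccc1 | intermediate
6 | 4-ethenylphenyl acetate (4-acetoxystyrene) | CC(=O)Oc1ccc(C=C)cc1 | starting material
7 | 4-[2-(9-borabicyclo[3.3.1]nonan-9-yl)ethyl]phenyl acetate (formed in the flask, not isolated) | CC(=O)Oc1ccc(CCB2C3CCCC2CCC3)cc1 | intermediate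
8 | 4-[2-[2,5-bis(benzyloxy)phenyl]ethyl]phenyl acetate (formed in the flask, not isolated) | CC(=O)Oc1ccc(CCc2cc(OCc3ccccc3)ccc2OCc2ccccc2)cc1 | intermediate
9 | 4-[2-[2,5-bis(benzyloxy)phenyl]ethyl]phenol | Oc1ccc(CCc2cc(OCc3ccccc3)ccc2OCc2ccccc2)cc1 | intermediate
10 | 2-bromo-N-methoxy-N-methylacetamide | CON(C)C(=O)CBr | starting material
11 | 2-[4-[2-[2,5-bis(benzyloxy)phenyl]ethyl]phenoxy]-N-methoxy-N-methylacetamide | CON(C)C(=O)COc1ccc(CCc2cc(OCc3ccccc3)ccc2OCc2ccccc2)cc1 | intermediate
12 | 1-[4-[2-[2,5-bis(benzyloxy)phenyl]ethyl]phenoxy]but-3-en-2-one | C=CC(=O)COc1ccc(CCc2cc(OCc3ccccc3)ccc2OCc2ccccc2)cc1 | intermediate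
13 | 6-[4-[2-[2,5-bis(benzyloxy)phenyl]ethyl]phenoxy]-2-[2-(3-methoxyphenyl)ethyl]-5-oxohexanal (racemic; formed in the flask, not isolated) | COc1cccc(CCC(C=O)CCC(=O)COc2ccc(CCc3cc(OCc4ccccc4)ccc3OCc3ccccc3)cc2)c1 | intermediate
14 | 2-[4-[2-[2,5-bis(benzyloxy)phenyl]ethyl]phenoxy]-3-hydroxy-4-[2-(3-methoxyphenyl)ethyl]cyclohexan-1-one (mixture of diastereomers; formed in the flask, not isolated) | COc1cccc(CCC2CCC(=O)C(Oc3ccc(CCc4cc(OCc5ccccc5)ccc4OCc4ccccc4)cc3)C2O)c1 | intermediate
15 | 2-[4-[2-[2,5-bis(benzyloxy)phenyl]ethyl]phenoxy]-4-[2-(3-methoxyphenyl)ethyl]cyclohex-2-en-1-one (racemic at C4) | COc1cccc(CCC2CCC(=O)C(Oc3ccc(CCc4cc(OCc5ccccc5)ccc4OCc4ccccc4)cc3)=C2)c1 | intermediate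
16 | 2-[4-[2-[2,5-bis(benzyloxy)phenyl]ethyl]phenoxy]-4-[2-(3-methoxyphenyl)ethyl]phenol | COc1cccc(CCc2ccc(O)c(Oc3ccc(CCc4cc(OCc5ccccc5)ccc4OCc4ccccc4)cc3)c2)c1 | intermediate
17 | 2-[2-[4-[2-hydroxy-5-[2-(3-methoxyphenyl)ethyl]phenoxy]phenyl]ethyl]benzene-1,4-diol | COc1cccc(CCc2ccc(O)c(Oc3ccc(CCc4cc(O)ccc4O)cc3)c2)c1 | target

**Count**

Total steps: 9. Longest linear sequence: 7 steps (steps 3 to 9, from 2-bromobenzene-1,4-diol 4).

**Steps most likely to fail**

Step 7. The cross Michael addition may be outrun by self-aldol condensation of the aldehyde and by amine- or base-induced oligomerisation of the vinyl ketone, and the aldol closure may stall before dehydration. The fallback sets out from 3 and 12 and comes back at 15. The enamine is made stoichiometrically and apart from the enone: 3 with pyrrolidine (K2CO3, toluene, rt) should give (E)-1-[4-(3-methoxyphenyl)but-1-en-1-yl]pyrrolidine F1, which is freed from excess amine. F1 is combined with 12 in MeCN at 0 °C to rt and should add in the Stork manner, the adduct being held as the 2-(pyrrolidin-1-yl)-3,4-dihydro-2H-pyran F2. Buffered hydrolysis (AcOH, NaOAc, H2O) opens F2 to keto aldehyde 13, which is isolated here and closed to 15 in a separate acid-mediated aldol condensation (TsOH, toluene, 80 °C).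

Step 8. The catalytic dehydrogenation may stop at partial conversion through precipitation of zerovalent palladium, or the electron-rich phenol formed may be oxidised further under oxygen. The fallback sets out from 15 and comes back at 16. Kinetic deprotonation at C6 with LiN(iPr)2 (THF, −78 °C) and trapping with PhSeCl should give 2-[4-[2-[2,5-bis(benzyloxy)phenyl]ethyl]phenoxy]-4-[2-(3-methoxyphenyl)ethyl]-6-(phenylselanyl)cyclohex-2-en-1-one F3. Oxidation with H2O2 and pyridine in CH2Cl2 at 0 °C gives the selenoxide, whose syn elimination toward C5 yields the cyclohexa-2,5-dienone, and this tautomerises to 16.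

Step 6. The liberated N-methoxy-N-methylamine, or a second equivalent of the Grignard reagent, may add in conjugate fashion to the new enone during reaction or quench, and the enone may polymerise on concentration. The fallback sets out from 11 and comes back at 12, and it forms the enone under neutral conditions with no amine present. Reduction of 11 with iBu2AlH (THF, −78 °C) should give 2-[4-[2-[2,5-bis(benzyloxy)phenyl]ethyl]phenoxy]acetaldehyde F4. Addition of CH2=CHMgBr (THF, −78 °C) gives racemic 1-[4-[2-[2,5-bis(benzyloxy)phenyl]ethyl]phenoxy]but-3-en-2-ol F5, and oxidation with Dess–Martin periodinane and NaHCO3 in CH2Cl2 gives 12.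

**Further compounds**

F1 | step 7 | (E)-1-[4-(3-methoxyphenyl)but-1-en-1-yl]pyrrolidine | COc1cccc(CC/C=C/N2CCCC2)c1
F2 | step 7 | 6-[[4-[2-[2,5-bis(benzyloxy)phenyl]ethyl]phenoxy]methyl]-3-[2-(3-methoxyphenyl)ethyl]-2-(pyrrolidin-1-yl)-3,4-dihydro-2H-pyran (mixture of diastereomers) | COc1cccc(CCC2CC=C(COc3ccc(CCc4cc(OCc5ccccc5)ccc4OCc4ccccc4)cc3)OC2N2CCCC2)c1
F3 | step 8 | 2-[4-[2-[2,5-bis(benzyloxy)phenyl]ethyl]phenoxy]-4-[2-(3-methoxyphenyl)ethyl]-6-(phenylselanyl)cyclohex-2-en-1-one (mixture of diastereomers) | COc1cccc(CCC2CC([Se]c3ccccc3)C(=O)C(Oc3ccc(CCc4cc(OCc5ccccc5)ccc4OCc4ccccc4)cc3)=C2)c1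
F4 | step 6 | 2-[4-[2-[2,5-bis(benzyloxy)phenyl]ethyl]phenoxy]acetaldehyde | O=CCOc1ccc(CCc2cc(OCc3ccccc3)ccc2OCc2ccccc2)cc1
F5 | step 6 | 1-[4-[2-[2,5-bis(benzyloxy)phenyl]ethyl]phenoxy]but-3-en-2-ol (racemic) | C=CC(O)COc1ccc(CCc2cc(OCc3ccccc3)ccc2OCc2ccccc2)cc1
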